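- Two questions stand on this flask, both about the moment when 50% of its substrate counts as reacted.

| flask | substrate | reagent | free catalyst | remark |
|---|---|---|---|---|
| ash | 20 mM | 10 mM | 0.94 mM | the very flask that is asked about, followed so far |
| flask | 20 mM | 10.0 mM | 0.94 mM |  |

ash run (percent of the substrate charged): time / min: target / % = 0.500: 0; 1.00: 1.8; 1.50: 2.5; 2.50: 6.3; 4.00: 11.2; 8.00: 21.6

(standard deviation of a reading: 0.5 percentage points)

1. apparent order in reagent when 50% of the substrate are converted (percent change of the rate of making target for one percent more reagent charged)
2. apparent order in free catalyst when 50% of the substrate are converted (percent change of the rate of making target for one percent more free catalyst charged)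

- the analysis behind the earlier runs scatters by 0.5 percentage points, standard deviation
- steps that have been proposed: substrate + free catalyst -> catalyst intermediate A; catalyst intermediate A -> catalyst intermediate B; reagent + catalyst intermediate B <-> catalyst intermediate C; catalyst intermediate C <-> catalyst intermediate D; catalyst intermediate D <-> released group + catalyst intermediate E; catalyst intermediate E -> free catalyst + target; substrate <-> dormant form
- what has gone from substrate into another species counts as reacted, even if it can come back
- no earlier run changes the charge of free catalyst; that part of a forecast is a guess
- no earlier run changes the charge of reagent; that part of a forecast is a guess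

- First instants: catalyst takes up substrate and has to pass through its intermediates before target appears, and this flask reads 0% target at 0.500 min.
- Middle: each target costs one substrate and one reagent on the proposed steps, and between 4.00 min and 8.00 min the readings of this flask give target at 0.520 mM min⁻¹.
- End: in this flask reagent is the limiting reagent, at 10.0 mM against 20 mM of substrate, so I reckon with the ceiling, the reagent charge over the substrate charge, 50.0%: the share of the substrate charged that can become target.
- My rule: the spent share of the reagent charge is the target reading over the ceiling, plus what sits in catalyst intermediates C, D and E, the forms that carry reagent on the proposed steps. At 8.00 min the target reading gives 43.2% spent before that addition.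
- What is about to matter: the ceiling equals the conversion asked about, so [reagent] at that moment depends on how much of the reacted substrate is target; dormant form also counts as reacted and uses no reagent on the proposed steps, and these readings show target and no other species.
- The forecast gives 3 in reagent and 1.3 in free catalyst, holding that at this moment “reagent is nearly exhausted”. I keep the reagent left open until the target at that moment is seen, so I commit to the rule and not to that number.
- This flask reaches the conversion at 0.163 h, with apparent orders 0.70 in reagent and 0.86 in free catalyst, both lower than the forecast.

    substrate + free catalyst → catalyst intermediate A (k = 3.70 M⁻¹ s⁻¹)
    catalyst intermediate A → catalyst intermediate B (k = 0.0760 s⁻¹)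
    reagent + catalyst intermediate B ⇌ catalyst intermediate C (K = 100 M⁻¹, k = 700 M⁻¹ s⁻¹)
    catalyst intermediate C ⇌ catalyst intermediate D (K = 1.30, k = 0.110 s⁻¹)
    catalyst intermediate D ⇌ released group + catalyst intermediate E (K = 0.0190 M, k = 0.0560 s⁻¹)
    catalyst intermediate E → free catalyst + target (k = 7.20 s⁻¹)
    substrate ⇌ dormant form (K = 1.30, k = 6.00 × 10⁻⁴ s⁻¹)

- At 0.154 h this flask uses substrate in the step to catalyst intermediate A at 1.2 times the rate of the forward step to dormant form, and at 0.150 h it holds 20.6% of the substrate charged as dormant form beside 23.0% as target. With the ceiling of 50.0%, that target leaves 54.0% of the reagent charge, catalyst intermediates C, D and E hold another 3.08% of it, and the flask shows 50.8% of reagent left.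

The numbers in the tables were generated by integration for substances that don't exist; the scatter is artificial.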